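## Structural features

The target is a biflavone ether without any stereocentre. Two 2-aryl-4H-chromen-4-one units, each a benzo ring A fused to a 4-pyranone ring C with an aryl ring B on C2, are joined by one diaryl ether oxygen between C8 of ring A of unit 1 and C4' of ring B of unit 2. Unit 1 carries a chelated 5-hydroxyl, a 7-methoxyl and a 4'-methoxyl; unit 2 carries free 5- and 7-hydroxyls. Because there are no stereocentres, none stand next to each other; the only stereochemical element met on the way is the geometry of an enol-ether double bond, which is erased when ring C of unit 1 closes. The fragile points are these: both pyranones open at C2 under hydroxide or alkoxide; a 5-hydroxyflavone with an unsymmetrical ring A can open and reclose on the other ortho oxygen in hot aqueous mineral acid (Wessely–Moser), which would turn the 8-aryloxy into the 6-aryloxy isomer; and methyl ethers coexist with free phenols, so no late global methylation or demethylation is possible. The real difficulty is ring A of unit 1, a 1,2,3,5-tetraoxygenated benzene whose four oxygens are all different (pyranone O1 on C8a, aryl ether on C8, methyl ether on C7, free hydroxyl on C5). Unit 2 derives from a threefold-symmetric triphenol and raises no regiochemical question. The key step exploits the fact that O1 on C8a is the direct neighbour of the aryloxy carbon C8: if ring C is grown from an enol ether on that oxygen, one ortho carbon is occupied and only the future C4a (between O1 and the free hydroxyl, para to the methoxyl) can be acylated, so C4–C4a closure can give only the 8-aryloxy-5-hydroxy-7-methoxy pattern.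

## Logic of the disconnections

14 to 11 and 12. The O1–C2 and C4–C4a bonds of ring C of unit 2 are cut. The cut is made here because 12 is threefold symmetric, so every acylation site and every hydroxyl is equivalent and no protecting group is needed. The gain is the removal of a whole ring and three hydroxyls; what remains, 11, contains only one flavone. The demand is that the forward condensation runs without acid, so that unit 1 does not isomerise and no coumarin forms, and that 11 tolerates a hot melt.

11 to 10. The C–C bond between the ketone alpha carbon (future C3 of unit 2) and the ester carbonyl (future C4) is cut. The reason is that an aryl methyl ketone is a robust spectator that can be carried from the first step. The gain is one functional group less. The demand is a base-mediated C-acylation in the presence of a chelated phenol and a pyranone.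

10 to 9. The C4–C4a bond of unit 1 is cut, opening ring C to an aryl enol ether acid. This is the strategic cut, because in 9 the position of the future ring oxygen is already fixed next to the aryloxy carbon. The gain is that the flavone problem becomes a problem of a trisubstituted diaryl ether phenol. The demand is an acid medium that equilibrates the alkene geometry, acylates only the free ortho carbon and stays anhydrous.

9 to 7 (through 8). No skeletal bond is cut. The C–O bond of the free hydroxyl is traced back to a C–CHO bond, and the acid to its methyl ester. The formyl group is chosen as the latent hydroxyl because in 1 it also makes one hydroxyl markedly more acidic than the other, and because it sits para to an aryloxy group, which favours aryl migration. The gain is that one oxidation and one hydroxide treatment deliver both the phenol and the acid. The demand is a peracid step that spares the enol ether and the methyl ketone.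

7 to 3 and 6. The vinyl C–O bond (future O1–C2 of unit 1) is cut. The reason is convergence: 6 brings all three carbons of ring C together with ring B of unit 1. The gain is two fragments of similar size. The demand is a conjugate addition of the single free hydroxyl of 3 under base mild enough for an aldehyde and a methyl ketone in the same molecule.

3 to 1 and 2. The diaryl ether O–C4' bond is cut. The reason is that 2 is activated for substitution by the very acetyl group that later becomes C2 and C3 of unit 2, and that the two hydroxyls of 1 differ in acidity. The gain is two commercial compounds. The demand is arylation of the mono-anion only.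

6 to 4 (through 5). The bond between the alkyne carbon and the ester carbonyl is cut. The reason is that 4 is commercial and acetylide acylation is routine. The demand is low temperature, to avoid a second addition.

## Other disconnections considered

Alternative 1: The cut is through the C3'–C4' and C5'–C6' bonds of ring B of unit 2, so that this benzene ring is built and not bought. In the forward key step the aryl ethynyl ether A1 adds as an electron-rich dienophile across C3 and C6 of methyl coumalate A2, and the bridged lactone loses CO2 to give the para-aryloxybenzoate A3.
- In favour: the ether oxygen is on ring A of unit 1 before ring B exists, so no substitution by a hindered, stabilised phenoxide is needed. The polarisation of both partners (nucleophilic terminal alkyne carbon to C6 of A2) should place the oxygen para to the ester. The step is neutral and metal-free, with CO2 as the only by-product. The aldehyde is masked in A3, so no aldehyde and enolisable ketone coexist.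
- Against, here: A1 is an ynol ether of a 2,6-dioxygenated phenol. It would need a multi-step dichlorovinyl ether and strong-base elimination sequence, and it is prone to ketene formation at the temperature such cycloadditions need. The phenol behind A1 must have its more acidic hydroxyl free and the less acidic one protected, the reverse of what direct protection gives. A3 is an ester and not a methyl ketone, so unit 2 needs a longer acylation, rearrangement, cyclisation and deprotection end game. The step does nothing for the 8- versus 6-aryloxy question, so ring C of unit 1 would still have to be closed as in the chosen plan.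
- Comparison: on structure, it spends the key step on a para-disubstituted benzene that the chosen plan takes ready-made from 2. On mechanism, the pericyclic step is at least the equal of the substitution in step 1, and it is the better of the two in functional-group tolerance and in excluding double arylation. On step economy it is clearly worse, needing roughly twice as many operations to reach the stage of 10.

Alternative 2: The cut is at C2=C3 of unit 2. In the forward key step the phosphorane carbon of ylide A4 attacks the neighbouring aryl ester carbonyl (intramolecular Wittig olefination of an ester), and loss of triphenylphosphine oxide closes ring C of unit 2 to give the dibenzyl ether A5, which needs hydrogenolysis to reach 14.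
- In favour: the ring closes in a refluxing aromatic solvent under neutral conditions, far more gently than the melt of step 7. On this point the alternative is the better plan. Benzyl ethers should make the penultimate compound soluble and easy to purify. Ring B would come from a 4-fluorobenzoate, which is as good a substitution partner as 2 and has no enolisable ketone, so it is an equal or slightly better spectator for steps 1, 3 and 4.
- Against, here: A4 requires a benzoic acid of unit 1 to be esterified with a hindered, doubly benzylated ortho-hydroxyphenacyl phosphonium salt that itself takes several steps. The free 5-hydroxyl of unit 1 can compete in that esterification. A stoichiometric phosphine oxide is produced, and a final deprotection is needed. The regiochemistry of unit 1 is not addressed at all.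
- Comparison: on structure, it deals with the easy unit. On mechanism, it is as dependable as the Claisen and Mentzer pair, and milder. On step economy it costs about six to eight operations where the chosen plan uses two.

Alternative 3: The cut is through C3–C4 and O1–C2 of unit 1, so ring C of unit 1 comes from a salicylaldehyde and an aroyl carbene equivalent. In the forward key step, with [(C5Me5)RhCl2]2 and AgSbF6, the phenol of A6 directs a cationic trivalent rhodium centre to the formyl C–H bond. The acyl–rhodium species takes up the carbene from sulfoxonium ylide A7, forming C3–C4, and the ortho-hydroxyaryl 1,3-diketone cyclodehydrates (O1–C2) to A8.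
- In favour: two bonds of ring C form in one catalytic operation, with no strong acid and no alkene-geometry or indenone issue. The closure itself is milder than step 5 and is the better on that count. The position of O1 is inherited from the phenol of A6, so with isomerically pure A6 the 8-aryloxy pattern is as secure as in the chosen plan; on this point the two are equal.
- Against, here: the difficulty moves to A6, a pentasubstituted benzaldehyde. It needs the same differentiation of oxygens as 9, plus a benzyl ether and a regioselective ortho-formylation. Its formyl group is flanked by two ortho substituents. A precious-metal catalyst and a silver salt are required. A8 carries an ester and a benzyl ether, so unit 2 again needs the longer end game and a deprotection.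
- Comparison: on structure, the same ring is made, but the regiochemistry rests on the synthesis of A6 and not on a blocked ortho position. On mechanism, the organometallic cascade has more possible off-cycle paths (decarbonylation of the acyl metal, consumption of the ylide) than a Friedel–Crafts closure. On step economy it is several steps longer.

Key step: step 5

Remarks on the chemistry:
- The atom mapping of 9 to 10 and on to 14 was checked and is consistent. The ring carbon between the enol-ether oxygen and the hydroxyl becomes C4a, the hydroxyl becomes 5-OH, the methoxyl 7-OMe, and the aryloxy carbon C8. Z is the geometry with aryloxy and carboxyl cis, the one that can close the pyranone. No structure needed correction.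
- The design departs from a tert-butyl ester route in two ways. A methyl ester is used, so that one hydroxide treatment frees phenol and acid and no tert-butyl cation meets the electron-rich ring. The first step is run on the mono-anion of 1.
- Z is written for 7, 8 and 9 because anti addition is expected; any E isomer is carried along, since the geometry is equilibrated in step 5.
- Phenoxides, enolates and single mechanistic intermediates (acylium ion, Criegee adduct) are not numbered; the lithium acetylide 5, the aryl formate 8 and the diketone 13 are.

## Steps

Step 1
Reactants: 1 5-hydroxyvanillin (3,4-dihydroxy-5-methoxybenzaldehyde); 2 4'-fluoroacetophenone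
Product: 3 4-(4-acetylphenoxy)-3-hydroxy-5-methoxybenzaldehyde
Conditions: K2CO3 (0.55 equiv), 2 (1.0 equiv), DMSO, 110 °C, N2; aq. HCl work-up
Reagents that add atoms: none
Why: Nucleophilic aromatic substitution by addition–elimination, in which the para-acetyl group of 2 stabilises the Meisenheimer adduct and fluoride is the leaving group best suited to the rate-limiting addition. With one equivalent of base only the hydroxyl para to the formyl group of 1 is ionised (it is markedly the more acidic), so the aryl group should go to O4; the neighbouring hydroxyl stays protonated and hydrogen-bonded, which should suppress double arylation and aryl migration between the two oxygens.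

Step 2
Reactants: 4 4-ethynylanisole
Product: 6 methyl 3-(4-methoxyphenyl)prop-2-ynoate, via lithium acetylide 5 (not isolated)
Conditions: n-BuLi, THF, −78 °C; ClCO2Me, −78 °C to rt
Reagents that add atoms: methyl chloroformate, COC(=O)Cl
Why: Deprotonation of the terminal alkyne and C-acylation of the lithium acetylide with a chloroformate, a standard alkynoate synthesis; the low temperature prevents a second addition to the ester.

Step 3
Reactants: 3 4-(4-acetylphenoxy)-3-hydroxy-5-methoxybenzaldehyde; 6 methyl 3-(4-methoxyphenyl)prop-2-ynoate
Product: 7 methyl (Z)-3-[2-(4-acetylphenoxy)-5-formyl-3-methoxyphenoxy]-3-(4-methoxyphenyl)prop-2-enoate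
Conditions: Cs2CO3 (0.3 equiv), DMF, 70 °C, N2
Reagents that add atoms: none
Why: Base-catalysed oxa-Michael addition of the only free phenol of 3 to the alkynoate, the first half of the Ruhemann flavone synthesis; anti addition should place the aryloxy group cis to the ester (Z). Catalytic carbonate in dry DMF at moderate temperature is chosen so that the aldehyde and the methyl ketone do not condense with each other.

Step 4
Reactants: 7 methyl (Z)-3-[2-(4-acetylphenoxy)-5-formyl-3-methoxyphenoxy]-3-(4-methoxyphenyl)prop-2-enoate
Product: 9 (Z)-3-[2-(4-acetylphenoxy)-5-hydroxy-3-methoxyphenoxy]-3-(4-methoxyphenyl)prop-2-enoic acid, via aryl formate 8 (not isolated)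
Conditions: mCPBA (1.2 equiv), CH2Cl2, 0 °C to rt; aq. Na2SO3/NaHCO3 wash, crude 8; LiOH (5 equiv), THF/MeOH/H2O, 40 °C, degassed; 1 M HCl
Reagents that add atoms: meta-chloroperoxybenzoic acid, O=C(OO)c1cccc(Cl)c1; lithium hydroxide, [Li+].[OH-]
Why: Baeyer–Villiger oxidation, in which the peracid adds to the formyl group and the aryl ring migrates in the Criegee adduct because it carries an aryloxy group para to the migrating carbon; the ester-conjugated enol ether and the aryl methyl ketone should react far more slowly with a slight excess of peracid at or below room temperature. One hydroxide treatment then cleaves the formate and saponifies the methyl ester (the classical hydrolysis of beta-aryloxycinnamates), so no acidic deprotection is needed before the key step.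

Step 5
Reactants: 9 (Z)-3-[2-(4-acetylphenoxy)-5-hydroxy-3-methoxyphenoxy]-3-(4-methoxyphenyl)prop-2-enoic acid
Product: 10 8-(4-acetylphenoxy)-5-hydroxy-7-methoxy-2-(4-methoxyphenyl)chromen-4-one
Conditions: Eaton's reagent (7.7 wt% P2O5 in CH3SO3H), dilute, 25 to 45 °C, N2; poured onto ice
Reagents that add atoms: none
Why: This is the ring-closing half of the Ruhemann flavone synthesis, an intramolecular Friedel–Crafts acylation. The carboxylic acid is turned by P2O5/CH3SO3H into a mixed anhydride or acylium ion, the ring carbon between the enol-ether oxygen and the free hydroxyl attacks it, and loss of a proton restores ring A and gives the chelated 5-hydroxy-4-pyranone. Ring C closes as a six-membered ring by exo attack of the arene on the activated carboxyl carbon (6-exo-trig for the mixed anhydride, 6-exo-dig for a free acylium ion), forming only the C4–C4a bond. The tether can reach only the two carbons ortho to the enol-ether oxygen, and one of them carries the 4-acetylphenoxy group, so substitution can occur only at the other, which is also activated by two ortho oxygens and a para methoxyl; this fixes the 8-aryloxy-5-hydroxy-7-methoxy pattern and excludes the 6-aryloxy isomer. Only the Z acid can close the pyranone, but in the strong acid the enol ether is reversibly protonated at the alpha carbon to a 4-methoxyphenyl-stabilised oxocarbenium ion, so E and Z interconvert and both should drain through the Z isomer. Indenone formation from the E acid would need a five-membered closure onto a position meta to the methoxyl of ring B and should not compete, and the acetyl group is merely protonated while its deactivated ring is not attacked. No stereocentre is formed, and the anhydrous medium and low temperature should prevent both hydrolysis of the enol ether and ring-opening isomerisation of the product.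

Step 6
Reactants: 10 8-(4-acetylphenoxy)-5-hydroxy-7-methoxy-2-(4-methoxyphenyl)chromen-4-one
Product: 11 ethyl 3-[4-[[5-hydroxy-7-methoxy-2-(4-methoxyphenyl)-4-oxochromen-8-yl]oxy]phenyl]-3-oxopropanoate
Conditions: NaH (4 equiv), (EtO)2CO (10 equiv), THF, reflux; AcOH, 0 °C
Reagents that add atoms: diethyl carbonate, CCOC(=O)OCC
Why: Crossed Claisen condensation (carbethoxylation) of the methyl ketone enolate with diethyl carbonate, driven by deprotonation of the beta-keto ester as it forms. The first equivalent of NaH is taken by the chelated 5-hydroxyl, whose phenoxide is a poor nucleophile, and the pyranone has no enolisable position; the acidic quench should reclose any pyranone opened reversibly by ethoxide.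

Step 7
Reactants: 11 ethyl 3-[4-[[5-hydroxy-7-methoxy-2-(4-methoxyphenyl)-4-oxochromen-8-yl]oxy]phenyl]-3-oxopropanoate; 12 phloroglucinol (benzene-1,3,5-triol, anhydrous)
Product: 14 5,7-dihydroxy-2-[4-[[5-hydroxy-7-methoxy-2-(4-methoxyphenyl)-4-oxochromen-8-yl]oxy]phenyl]chromen-4-one, via beta-diketone 13 (not isolated)
Conditions: 12 (3 equiv), neat melt, 240 °C, N2, ethanol and water distilled off
Reagents that add atoms: none
Why: Mentzer pyrone synthesis (thermal, acid-free condensation of a beta-keto ester with a phenol): loss of ethanol gives an acylketene or aryl ester that C-acylates 12, and the ortho-hydroxyaryl 1,3-diketone 13 cyclodehydrates onto the aryl ketone carbonyl to form ring C of unit 2. The symmetry of 12 removes any regiochemical question, and the absence of acid should avoid both coumarin formation and ring-opening isomerisation of unit 1.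

## Compound list

1 | 5-hydroxyvanillin (3,4-dihydroxy-5-methoxybenzaldehyde) | COc1cc(C=O)cc(O)c1O | starting material
2 | 4'-fluoroacetophenone | CC(=O)c1ccc(F)cc1 | starting material
3 | 4-(4-acetylphenoxy)-3-hydroxy-5-methoxybenzaldehyde | CC(=O)c1ccc(Oc2c(O)cc(C=O)cc2OC)cc1 | intermediate
4 | 4-ethynylanisole | C#Cc1ccc(OC)cc1 | starting material
5 | lithium (4-methoxyphenyl)acetylide, not isolated | [Li]C#Cc1ccc(OC)cc1 | intermediate
6 | methyl 3-(4-methoxyphenyl)prop-2-ynoate | COC(=O)C#Cc1ccc(OC)cc1 | intermediate
7 | methyl (Z)-3-[2-(4-acetylphenoxy)-5-formyl-3-methoxyphenoxy]-3-(4-methoxyphenyl)prop-2-enoate | CC(=O)c1ccc(Oc2c(OC)cc(C=O)cc2O/C(=C\C(=O)OC)c2ccc(OC)cc2)cc1 | intermediate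
8 | methyl (Z)-3-[2-(4-acetylphenoxy)-5-(formyloxy)-3-methoxyphenoxy]-3-(4-methoxyphenyl)prop-2-enoate, not isolated | CC(=O)c1ccc(Oc2c(OC)cc(OC=O)cc2O/C(=C\C(=O)OC)c2ccc(OC)cc2)cc1 | intermediate
9 | (Z)-3-[2-(4-acetylphenoxy)-5-hydroxy-3-methoxyphenoxy]-3-(4-methoxyphenyl)prop-2-enoic acid | CC(=O)c1ccc(Oc2c(OC)cc(O)cc2O/C(=C\C(=O)O)c2ccc(OC)cc2)cc1 | intermediate
10 | 8-(4-acetylphenoxy)-5-hydroxy-7-methoxy-2-(4-methoxyphenyl)chromen-4-one | CC(=O)c1ccc(Oc2c(OC)cc(O)c3c(=O)cc(-c4ccc(OC)cc4)oc23)cc1 | intermediate
11 | ethyl 3-[4-[[5-hydroxy-7-methoxy-2-(4-methoxyphenyl)-4-oxochromen-8-yl]oxy]phenyl]-3-oxopropanoate | CCOC(=O)CC(=O)c1ccc(Oc2c(OC)cc(O)c3c(=O)cc(-c4ccc(OC)cc4)oc23)cc1 | intermediate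
12 | phloroglucinol (benzene-1,3,5-triol) | Oc1cc(O)cc(O)c1 | starting material
13 | 1-[4-[[5-hydroxy-7-methoxy-2-(4-methoxyphenyl)-4-oxochromen-8-yl]oxy]phenyl]-3-(2,4,6-trihydroxyphenyl)propane-1,3-dione, not isolated | O=C(CC(=O)c1c(O)cc(O)cc1O)c1ccc(Oc2c(OC)cc(O)c3c(=O)cc(-c4ccc(OC)cc4)oc23)cc1 | intermediate
14 | 5,7-dihydroxy-2-[4-[[5-hydroxy-7-methoxy-2-(4-methoxyphenyl)-4-oxochromen-8-yl]oxy]phenyl]chromen-4-one | COc1ccc(-c2cc(=O)c3c(O)cc(OC)c(Oc4ccc(-c5cc(=O)c6c(O)cc(O)cc6o5)cc4)c3o2)cc1 | target

## Step count and least certain steps

Total: 7 steps. Longest linear sequence: 6 steps (1, 3, 4, 5, 6, 7); step 2 is a one-step side branch.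

Step 5 (key step). The most likely failure is intermolecular acylation of the free phenol or of another electron-rich ring (oligomer formation) outrunning the ring closure. The second is cleavage of the enol ether by adventitious water, because protonation at the alpha carbon gives a cation that water traps readily. Fallback: change from dehydrative activation of the free acid in a Brønsted superacid to a masked phenol and a preformed acyl chloride closed by a mild Lewis acid. It sets out from 9 and comes back at 10.
- Acetylation of the phenol (Ac2O, pyridine, aqueous work-up to hydrolyse the mixed anhydride) should give (Z)-3-[5-acetoxy-2-(4-acetylphenoxy)-3-methoxyphenoxy]-3-(4-methoxyphenyl)prop-2-enoic acid F1.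
- Oxalyl chloride with catalytic DMF in CH2Cl2 should convert it into (Z)-3-[5-acetoxy-2-(4-acetylphenoxy)-3-methoxyphenoxy]-3-(4-methoxyphenyl)prop-2-enoyl chloride F2.
- SnCl4 in CH2Cl2 at −20 to 0 °C should close the same C4–C4a bond, still at the only free ortho carbon, to 8-(4-acetylphenoxy)-7-methoxy-2-(4-methoxyphenyl)-4-oxochromen-5-yl acetate F3.
- K2CO3 in methanol at room temperature removes the acetate and returns 10.

Step 1. The likely failures are arylation of the wrong oxygen or of both, slow substitution by a hindered and resonance-stabilised phenoxide, base-induced migration of the activated aryl group between the two neighbouring oxygens, and aldol condensation between formyl and acetyl groups at the temperature needed. Fallback: remove the choice between two hydroxyls by starting from a phenol with only one, and introduce the second oxygen through boron. It sets out from 2 and comes back at 3.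
- 5-Bromovanillin (3-bromo-4-hydroxy-5-methoxybenzaldehyde) F4 is arylated with 2 (K2CO3, DMSO, 120 °C; forcing conditions are permissible because there is only one hydroxyl) to 4-(4-acetylphenoxy)-3-bromo-5-methoxybenzaldehyde F5.
- Miyaura borylation (B2pin2, PdCl2(dppf), KOAc, dioxane, 90 °C) should give 4-(4-acetylphenoxy)-3-methoxy-5-(4,4,5,5-tetramethyl-1,3,2-dioxaborolan-2-yl)benzaldehyde F6.
- Oxidation of the C–B bond with trimethylamine N-oxide in THF, an oxidant that leaves aldehydes and ketones alone, gives 3.

Step 3. The likely failure is sluggish addition to an alkynoate deactivated by its 4-methoxyphenyl group, which would force temperatures at which aldehyde–ketone condensation and aryl migration begin. Fallback: replace conjugate addition to the alkyne by addition–elimination on a vinyl halide, which is irreversible and should run at lower temperature. It sets out from 6 and comes back at 7.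
- Hydrobromination of 6 with LiBr in acetic acid (anti addition) should give methyl (Z)-3-bromo-3-(4-methoxyphenyl)prop-2-enoate F7.
- Substitution of F7 by the phenoxide of 3 (K2CO3, DMF, 40 °C), with retention of geometry, gives 7.

Step 4. The likely failures are hydride migration in place of aryl migration in the Criegee adduct (the ring is only moderately electron-rich, because its para oxygen is shared with an acetylphenyl group), oxidation of the enol-ether double bond by excess peracid, and hydroxide attack at the beta carbon of the vinylogous carbonate during saponification. Fallback: carry out the oxygen insertion before the enol ether exists and differentiate the two hydroxyls by size. It sets out from 3 and comes back at 9.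
- Baeyer–Villiger oxidation of 3 (mCPBA, CH2Cl2) and methanolysis of the formate (NaHCO3, MeOH) should give 1-[4-(2,4-dihydroxy-6-methoxyphenoxy)phenyl]ethan-1-one F8, from which any acid formed by hydride migration is removed by base extraction.
- The hydroxyl with no ortho substituent is silylated selectively (i-Pr3SiCl, imidazole, CH2Cl2, 0 °C) to 1-[4-[2-hydroxy-6-methoxy-4-[tri(propan-2-yl)silyloxy]phenoxy]phenyl]ethan-1-one F9.
- Addition of the remaining hydroxyl to 6, as in step 3, gives methyl (Z)-3-[2-(4-acetylphenoxy)-3-methoxy-5-[tri(propan-2-yl)silyloxy]phenoxy]-3-(4-methoxyphenyl)prop-2-enoate F10.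
- LiOH in aqueous THF/MeOH, followed by Bu4NF if the silyl ether persists, gives 9.

Step 7. The likely failures are thermal loss of the carbethoxy group (reversion towards 10) before acylation, poor mixing of a high-melting substrate in the melt, and O-acylation that does not go on to C-acylation. Fallback: form the same 1,3-diketone at low temperature by enolate acylation with a protected acyl chloride. It sets out from 10 (step 6 is then not needed) and comes back at 13 and hence 14.
- 2,4,6-Tris(benzyloxy)benzoic acid F11 is converted with oxalyl chloride and catalytic DMF into 2,4,6-tris(benzyloxy)benzoyl chloride F12.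
- The enolate of 10 (LiN(SiMe3)2, 3.2 equiv, THF, −78 °C; the excess base keeps the product deprotonated and favours C-acylation) is acylated with F12 to 1-[4-[[5-hydroxy-7-methoxy-2-(4-methoxyphenyl)-4-oxochromen-8-yl]oxy]phenyl]-3-[2,4,6-tris(benzyloxy)phenyl]propane-1,3-dione F13.
- Hydrogenolysis (H2, palladium on carbon, THF/EtOAc) gives 13.
- Catalytic p-toluenesulfonic acid in acetic acid at 60 °C closes 13 to 14.

## Further compounds

F1 | step 5 | (Z)-3-[5-acetoxy-2-(4-acetylphenoxy)-3-methoxyphenoxy]-3-(4-methoxyphenyl)prop-2-enoic acid | CC(=O)c1ccc(Oc2c(OC)cc(OC(C)=O)cc2O/C(=C\C(=O)O)c2ccc(OC)cc2)cc1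
F2 | step 5 | (Z)-3-[5-acetoxy-2-(4-acetylphenoxy)-3-methoxyphenoxy]-3-(4-methoxyphenyl)prop-2-enoyl chloride | CC(=O)c1ccc(Oc2c(OC)cc(OC(C)=O)cc2O/C(=C\C(=O)Cl)c2ccc(OC)cc2)cc1
F3 | step 5 | 8-(4-acetylphenoxy)-7-methoxy-2-(4-methoxyphenyl)-4-oxochromen-5-yl acetate | CC(=O)c1ccc(Oc2c(OC)cc(OC(C)=O)c3c(=O)cc(-c4ccc(OC)cc4)oc23)cc1
F4 | step 1 | 5-bromovanillin (3-bromo-4-hydroxy-5-methoxybenzaldehyde) | COc1cc(C=O)cc(Br)c1O
F5 | step 1 | 4-(4-acetylphenoxy)-3-bromo-5-methoxybenzaldehyde | CC(=O)c1ccc(Oc2c(Br)cc(C=O)cc2OC)cc1
F6 | step 1 | 4-(4-acetylphenoxy)-3-methoxy-5-(4,4,5,5-tetramethyl-1,3,2-dioxaborolan-2-yl)benzaldehyde | CC(=O)c1ccc(Oc2c(B3OC(C)(C)C(C)(C)O3)cc(C=O)cc2OC)cc1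
F7 | step 3 | methyl (Z)-3-bromo-3-(4-methoxyphenyl)prop-2-enoate | COC(=O)/C=C(\Br)c1ccc(OC)cc1
F8 | step 4 | 1-[4-(2,4-dihydroxy-6-methoxyphenoxy)phenyl]ethan-1-one | CC(=O)c1ccc(Oc2c(O)cc(O)cc2OC)cc1
F9 | step 4 | 1-[4-[2-hydroxy-6-methoxy-4-[tri(propan-2-yl)silyloxy]phenoxy]phenyl]ethan-1-one | CC(=O)c1ccc(Oc2c(O)cc(O[Si](C(C)C)(C(C)C)C(C)C)cc2OC)cc1
F10 | step 4 | methyl (Z)-3-[2-(4-acetylphenoxy)-3-methoxy-5-[tri(propan-2-yl)silyloxy]phenoxy]-3-(4-methoxyphenyl)prop-2-enoate | CC(=O)c1ccc(Oc2c(OC)cc(O[Si](C(C)C)(C(C)C)C(C)C)cc2O/C(=C\C(=O)OC)c2ccc(OC)cc2)cc1
F11 | step 7 | 2,4,6-tris(benzyloxy)benzoic acid | OC(=O)c1c(OCc2ccccc2)cc(OCc2ccccc2)cc1OCc1ccccc1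
F12 | step 7 | 2,4,6-tris(benzyloxy)benzoyl chloride | ClC(=O)c1c(OCc2ccccc2)cc(OCc2ccccc2)cc1OCc1ccccc1
F13 | step 7 | 1-[4-[[5-hydroxy-7-methoxy-2-(4-methoxyphenyl)-4-oxochromen-8-yl]oxy]phenyl]-3-[2,4,6-tris(benzyloxy)phenyl]propane-1,3-dione | O=C(CC(=O)c1c(OCc2ccccc2)cc(OCc2ccccc2)cc1OCc1ccccc1)c1ccc(Oc2c(OC)cc(O)c3c(=O)cc(-c4ccc(OC)cc4)oc23)cc1
A1 | alternative 1 | 2-[4-(ethynyloxy)-3-methoxy-5-(methoxymethoxy)phenyl]-1,3-dioxolane | C#COc1c(OC)cc(C2OCCO2)cc1OCOC
A2 | alternative 1 | methyl coumalate (methyl 2-oxo-2H-pyran-5-carboxylate) | COC(=O)C1=COC(=O)C=C1
A3 | alternative 1 | methyl 4-[4-(1,3-dioxolan-2-yl)-2-methoxy-6-(methoxymethoxy)phenoxy]benzoate | COC(=O)c1ccc(Oc2c(OC)cc(C3OCCO3)cc2OCOC)cc1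
A4 | alternative 2 | [3,5-bis(benzyloxy)-2-[2-(triphenyl-λ5-phosphanylidene)acetyl]phenyl] 4-[[5-hydroxy-7-methoxy-2-(4-methoxyphenyl)-4-oxochromen-8-yl]oxy]benzoate | COc1ccc(-c2cc(=O)c3c(O)cc(OC)c(Oc4ccc(C(=O)Oc5cc(OCc6ccccc6)cc(OCc6ccccc6)c5C(=O)C=P(c5ccccc5)(c5ccccc5)c5ccccc5)cc4)c3o2)cc1
A5 | alternative 2 | 5,7-bis(benzyloxy)-2-[4-[[5-hydroxy-7-methoxy-2-(4-methoxyphenyl)-4-oxochromen-8-yl]oxy]phenyl]chromen-4-one | COc1ccc(-c2cc(=O)c3c(O)cc(OC)c(Oc4ccc(-c5cc(=O)c6c(OCc7ccccc7)cc(OCc7ccccc7)cc6o5)cc4)c3o2)cc1
A6 | alternative 3 | methyl 4-[4-(benzyloxy)-3-formyl-2-hydroxy-6-methoxyphenoxy]benzoate | COC(=O)c1ccc(Oc2c(OC)cc(OCc3ccccc3)c(C=O)c2O)cc1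
A7 | alternative 3 | 2-[dimethyl(oxo)-λ6-sulfanylidene]-1-(4-methoxyphenyl)ethan-1-one | COc1ccc(C(=O)C=S(C)(C)=O)cc1
A8 | alternative 3 | methyl 4-[[5-(benzyloxy)-7-methoxy-2-(4-methoxyphenyl)-4-oxochromen-8-yl]oxy]benzoate | COC(=O)c1ccc(Oc2c(OC)cc(OCc3ccccc3)c3c(=O)cc(-c4ccc(OC)cc4)oc23)cc1
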